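**Plan**

- Units: 1 = upper epicatechin, 2 = epigallocatechin 3-O-gallate, 3 = inner epicatechin (built de novo), 4 = catechin terminus. Cuts, in order: twenty O–benzyl bonds; both aryl bonds at C4 of unit 3 (C4–C4a, which closes ring C of unit 3, and C4–C8 of unit 4) back to a diethyl acetal; O1–C2 of unit 3 (phenol + cis-epoxide); C4 of unit 2–aryl; C4 of unit 1–C8 of unit 2.
- Enabling feature: C4 of unit 3 is a methine between two 1,3,5-trioxygenated benzene rings (C4a of its own ring A and C8 of ring A of unit 4), so it is a latent aldehyde carbon. O1 ties it to ring A through a six-membered ring and leaves only one free ortho carbon, C4a.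
- Forward: units 1 and 2 are joined by hard-acid coupling while a C4 thioether on unit 2 stays latent. Silver activation of that thioether attaches ring A of unit 3 as a phenol, and the phenol opens a cis-epoxy acetal (O1–C2). One acid-mediated event then closes ring C of unit 3 and attaches unit 4; hydrogenolysis finishes.
- Stereochemistry: units 1, 2 and 4 come from the chiral pool. Each 4β interflavan bond arises by attack anti to the axial C3 oxygen. C2/C3 of unit 3 come from catalyst-controlled cis-epoxidation of a Z-alkene followed by SN2 inversion at the benzylic carbon. C4 of unit 3 is set in the key step.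

Key step: step 14

Assumption: the free C3 hydroxyls of units 1, 3 and 4 are carried unprotected, since silyl triflate- and silver-promoted flavan couplings tolerate secondary alcohols (transient silylation is reversed on work-up).

**Route**

Step 1
Reactants: 1 (−)-epicatechin
Product: 2 5,7,3',4'-tetra-O-benzyl-(−)-epicatechin
Conditions: BnBr (4.2 equiv), K2CO3, DMF, 0 °C to rt
Reagents that add atoms: benzyl bromide, BrCc1ccccc1
Why: Williamson etherification should benzylate only the four phenols (carbonate does not deprotonate the C3 alcohol) and touches no stereocentre.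

Step 2
Reactants: 2 5,7,3',4'-tetra-O-benzyl-(−)-epicatechin
Product: 3 4β-(2-ethoxyethoxy)-5,7,3',4'-tetra-O-benzylepicatechin (2R, 2,3-cis, 3,4-trans, 3-OH free)
Conditions: DDQ (2 equiv), 2-ethoxyethanol (5 equiv), CH2Cl2, rt
Reagents that add atoms: 2-ethoxyethanol, CCOCCO
Why: DDQ benzylic oxidation removes hydride from C4 (activated by the ortho and para oxygens of ring A), and the alcohol should trap the cation anti to the axial C3 hydroxyl.

Step 3
Reactants: 4 (−)-epigallocatechin
Product: 5 5,7,3',4',5'-penta-O-benzyl-(−)-epigallocatechin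
Conditions: BnBr (5.5 equiv), K2CO3, DMF, 0 °C to rt
Reagents that add atoms: benzyl bromide, BrCc1ccccc1
Why: Williamson etherification of the five phenols, with the C3 alcohol and both stereocentres untouched.

Step 4
Reactants: 5 5,7,3',4',5'-penta-O-benzyl-(−)-epigallocatechin
Product: 6 4β-(2-ethoxyethoxy)-5,7,3',4',5'-penta-O-benzylepigallocatechin
Conditions: DDQ (2 equiv), 2-ethoxyethanol (5 equiv), CH2Cl2, rt
Reagents that add atoms: 2-ethoxyethanol, CCOCCO
Why: the same DDQ benzylic oxidation with alcohol trapping anti to the C3 hydroxyl as in step 2.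

Step 5
Reactants: 6 4β-(2-ethoxyethoxy)-5,7,3',4',5'-penta-O-benzylepigallocatechin
Product: 7 4β-(2,6-dimethylphenylthio)-5,7,3',4',5'-penta-O-benzylepigallocatechin
Conditions: 2,6-dimethylbenzenethiol (3 equiv), BF3·OEt2 (0.2 equiv), CH2Cl2, −78 to −30 °C
Reagents that add atoms: 2,6-dimethylbenzenethiol, Cc1cccc(C)c1S
Why: Lewis acid-mediated O-to-S exchange through the C4 cation (thiolysis type) should place the thiol anti to the C3 hydroxyl; the hindered aryl thio group is chosen because it resists transfer to other cations later.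

Step 6
Reactants: 7 4β-(2,6-dimethylphenylthio)-5,7,3',4',5'-penta-O-benzylepigallocatechin; 8 3,4,5-tris(benzyloxy)benzoic acid
Product: 9 4β-(2,6-dimethylphenylthio)-5,7,3',4',5'-penta-O-benzylepigallocatechin 3-O-[3,4,5-tris(benzyloxy)benzoate]
Conditions: DCC (1.5 equiv), DMAP (0.2 equiv), CH2Cl2, rt
Reagents that add atoms: none
Why: Steglich esterification of the only free hydroxyl installs the protected gallate with retention at C3.

Step 7
Reactants: 3 4β-(2-ethoxyethoxy)-5,7,3',4'-tetra-O-benzylepicatechin; 9 thioether gallate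
Product: 10 thioether dimer: 5,7,3',4'-tetra-O-benzylepicatechin-(4β→8)-[4β-(2,6-dimethylphenylthio)-penta-O-benzylepigallocatechin 3-O-tris(benzyloxy)benzoate], upper 3-OH free
Conditions: TMSOTf (0.1 equiv), CH2Cl2, −78 °C, then Et3N; the thioether gallate is used in 2.5-fold excess
Reagents that add atoms: none
Why: Friedel–Crafts interflavan coupling of a 4-alkoxyflavan under hard-acid catalysis, in which C8 of 9 (ortho to O1) should attack the C4 cation anti to the axial C3 hydroxyl to set the 4β centre of unit 1; the hindered aryl thioether should stay inert at −78 °C (orthogonal activation) and the excess of 9 suppresses self-condensation of 3.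

Step 8
Reactants: 10 thioether dimer; 11 3,5-bis(benzyloxy)phenol
Product: 12 phenol dimer: the dimer of 10 in which C4β of unit 2 carries a 2-hydroxy-4,6-bis(benzyloxy)phenyl group in place of the thio group
Conditions: AgOTf (2 equiv), 4 Å MS, CH2Cl2, −30 to 0 °C; the phenol is used in fivefold excess
Reagents that add atoms: none
Why: thiophilic activation by silver generates the C4 cation of unit 2, which should be attacked anti to the participating 3-O-acyl group (4β) by the phenol carbon ortho to the free hydroxyl (Friedel–Crafts alkylation; two of the three open carbons are ortho, and any O-alkylated material should relay to the ortho carbon by O-to-C shift as in aryl C-glycoside synthesis).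

Step 9
Reactants: 13 4-bromo-1,2-bis(benzyloxy)benzene; 14 3,3-diethoxyprop-1-yne
Product: 15 1,2-bis(benzyloxy)-4-(3,3-diethoxyprop-1-yn-1-yl)benzene
Conditions: Pd(PPh3)2Cl2 (3 mol %), CuI (5 mol %), Et3N, 70 °C
Reagents that add atoms: none
Why: Sonogashira coupling joins the ring B carbon to the three-carbon chain, with C4 already at the aldehyde oxidation level as its acetal.

Step 10
Reactants: 15 aryl alkynyl acetal
Product: 16 (Z)-1,2-bis(benzyloxy)-4-(3,3-diethoxyprop-1-en-1-yl)benzene
Conditions: H2 (1 atm), Pd/CaCO3 poisoned with Pb(OAc)2 (Lindlar catalyst), quinoline, EtOAc, rt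
Reagents that add atoms: none
Why: Lindlar semihydrogenation delivers the Z-alkene by syn addition, and the poisoned catalyst should leave the benzyl ethers intact.

Step 11
Reactants: 16 Z-alkenyl acetal
Product: 17 (2S,3S)-2-[3,4-bis(benzyloxy)phenyl]-3-(diethoxymethyl)oxirane (cis)
Conditions: (S,S)-N,N'-bis(3,5-di-tert-butylsalicylidene)-1,2-cyclohexanediamine manganese chloride, (salen)MnCl (5 mol %), NaOCl aq (pH 11.3), 4-phenylpyridine N-oxide, CH2Cl2, 0 °C
Reagents that add atoms: sodium hypochlorite, [Na+].[O-]Cl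
Why: Jacobsen–Katsuki epoxidation of a cis-disubstituted aryl alkene, in which the catalyst should set both stereocentres (sense assigned by analogy with cis-cinnamate esters, benzylic carbon S with the (S,S) catalyst).

Step 12
Reactants: 12 phenol dimer; 17 cis-epoxy acetal
Product: 18 aryl ether acetal: 12 etherified at the phenolic oxygen with a (1R,2S)-1-[3,4-bis(benzyloxy)phenyl]-3,3-diethoxy-2-hydroxypropyl group
Conditions: Cs2CO3 (0.5 equiv), DMF, 60 °C; the epoxy acetal is used in twofold excess and the unreacted part is recovered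
Reagents that add atoms: none
Why: base-mediated SN2 opening of the aryl epoxide by the phenoxide at the benzylic carbon (activated, whereas the carbon next to the acetal is hindered and deactivated) with inversion (S to R) forms O1–C2 of unit 3 in an addition that keeps every atom of both partners; the carbinol centre is retained (S here, 3R after ring closure only through a priority change), which gives the threo array needed for a 2,3-cis ring.

Step 13
Reactants: 19 (+)-catechin
Product: 20 5,7,3',4'-tetra-O-benzyl-(+)-catechin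
Conditions: BnBr (4.2 equiv), K2CO3, DMF, 0 °C to rt
Reagents that add atoms: benzyl bromide, BrCc1ccccc1
Why: Williamson etherification of the four phenols, with both stereocentres untouched.

Step 14
Reactants: 18 aryl ether acetal; 20 5,7,3',4'-tetra-O-benzyl-(+)-catechin
Product: 22 icosa-O-benzyl ether of the target tetramer, via 4-ethoxyflavan 21 (not isolated)
Conditions: TMSOTf (0.3 equiv), 4 Å MS, CH2Cl2, −78 to −30 °C, then Et3N; the catechin ether is used in fourfold excess
Reagents that add atoms: none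
Why: Proposed new method: the silyl triflate should ionise the diethyl acetal to an oxocarbenium ion at C4, which is attacked by the only free carbon ortho to O1 on ring A of unit 3 to give 4-ethoxyflavan 21, whose ethoxy group ionises in turn to the C4 benzylic cation (stabilised by O1 and the 5- and 7-benzyloxy groups) that is captured by C8 of 20. The closest known reaction types are the acid-mediated cyclisation of 3-aryloxypropanal acetals to 4-alkoxychromans and the Lewis acid-mediated coupling of 4-alkoxyflavan-3-ols with flavan nucleophiles; running both in one flask on an open-chain 2-aryl-3-hydroxy substrate is the part without precedent. Ring C closes by a 6-exo-trig Friedel–Crafts alkylation (C4–C4a, the C=O+ bond lying outside the forming ring) through a chair-like arrangement with the C2 aryl group equatorial and the C3 oxygen axial. C4 is the one new stereocentre: the nucleophile should add to the half-chair cation anti to the axial C3 oxygen to give the 3,4-trans (4β) bond, and the same isomer is expected if 20 adds first and the ring closes second, because the catechin unit then prefers the pseudoaxial position trans to the C3 oxygen and away from the peri 5-benzyloxy group. The step needs ring closure to precede both intermolecular capture and ionisation of the benzylic aryl ether at C2 (secured by intramolecularity, the much easier ionisation of an acetal and −78 °C), C8 over C6 attack on 20 (the inherent preference of benzylated catechin) and suppression of self-condensation (the excess of 20).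

Step 15
Reactants: 22 icosa-O-benzyl ether of the target tetramer
Product: 23 epicatechin-(4β→8)-epigallocatechin 3-O-gallate-(4β→8)-epicatechin-(4β→8)-catechin (target)
Conditions: H2 (1 atm), Pd(OH)2/C, THF/MeOH/H2O, rt
Reagents that add atoms: none
Why: hydrogenolysis should cleave all twenty O-benzyl groups, while the gallate ester, the interflavan C–C bonds, the ring C–O bonds and every stereocentre are inert to hydrogen at 1 atm.

**Compound list**

1 | (−)-epicatechin, (2R,3R) | O[C@@H]1Cc2c(O)cc(O)cc2O[C@@H]1c1ccc(O)c(O)c1 | starting material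
2 | 5,7,3',4'-tetra-O-benzyl-(−)-epicatechin | O[C@@H]1Cc2c(OCc5ccccc5)cc(OCc5ccccc5)cc2O[C@@H]1c1ccc(OCc5ccccc5)c(OCc5ccccc5)c1 | intermediate
3 | 4β-(2-ethoxyethoxy)-5,7,3',4'-tetra-O-benzylepicatechin | O[C@@H]1[C@@H](OCCOCC)c2c(OCc5ccccc5)cc(OCc5ccccc5)cc2O[C@@H]1c1ccc(OCc5ccccc5)c(OCc5ccccc5)c1 | intermediate
4 | (−)-epigallocatechin, (2R,3R) | O[C@@H]1Cc2c(O)cc(O)cc2O[C@@H]1c1cc(O)c(O)c(O)c1 | starting material
5 | 5,7,3',4',5'-penta-O-benzyl-(−)-epigallocatechin | O[C@@H]1Cc2c(OCc5ccccc5)cc(OCc5ccccc5)cc2O[C@@H]1c1cc(OCc5ccccc5)c(OCc5ccccc5)c(OCc5ccccc5)c1 | intermediate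
6 | 4β-(2-ethoxyethoxy)-penta-O-benzylepigallocatechin | O[C@@H]1[C@@H](OCCOCC)c2c(OCc5ccccc5)cc(OCc5ccccc5)cc2O[C@@H]1c1cc(OCc5ccccc5)c(OCc5ccccc5)c(OCc5ccccc5)c1 | intermediate
7 | 4β-(2,6-dimethylphenylthio)-penta-O-benzylepigallocatechin | O[C@@H]1[C@@H](Sc5c(C)cccc5C)c2c(OCc5ccccc5)cc(OCc5ccccc5)cc2O[C@@H]1c1cc(OCc5ccccc5)c(OCc5ccccc5)c(OCc5ccccc5)c1 | intermediate
8 | 3,4,5-tris(benzyloxy)benzoic acid | OC(=O)c1cc(OCc2ccccc2)c(OCc2ccccc2)c(OCc2ccccc2)c1 | starting material
9 | 4β-(2,6-dimethylphenylthio)-penta-O-benzylepigallocatechin 3-O-[3,4,5-tris(benzyloxy)benzoate] | O=C(O[C@@H]1[C@@H](Sc5c(C)cccc5C)c2c(OCc5ccccc5)cc(OCc5ccccc5)cc2O[C@@H]1c1cc(OCc5ccccc5)c(OCc5ccccc5)c(OCc5ccccc5)c1)c1cc(OCc5ccccc5)c(OCc5ccccc5)c(OCc5ccccc5)c1 | intermediate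
10 | thioether dimer, tetra-O-benzylepicatechin-(4β→8)-[4β-(2,6-dimethylphenylthio)-penta-O-benzylepigallocatechin 3-O-tris(benzyloxy)benzoate] | O=C(O[C@@H]1[C@@H](Sc5c(C)cccc5C)c2c(OCc5ccccc5)cc(OCc5ccccc5)c([C@H]3c4c(OCc5ccccc5)cc(OCc5ccccc5)cc4O[C@H](c4ccc(OCc5ccccc5)c(OCc5ccccc5)c4)[C@@H]3O)c2O[C@@H]1c1cc(OCc5ccccc5)c(OCc5ccccc5)c(OCc5ccccc5)c1)c1cc(OCc5ccccc5)c(OCc5ccccc5)c(OCc5ccccc5)c1 | intermediate
11 | 3,5-bis(benzyloxy)phenol | Oc1cc(OCc2ccccc2)cc(OCc2ccccc2)c1 | starting material
12 | phenol dimer, as 10 with a 2-hydroxy-4,6-bis(benzyloxy)phenyl group at C4β of unit 2 | O=C(O[C@@H]1[C@@H](c2c(OCc5ccccc5)cc(OCc5ccccc5)cc2O)c2c(OCc5ccccc5)cc(OCc5ccccc5)c([C@H]3c4c(OCc5ccccc5)cc(OCc5ccccc5)cc4O[C@H](c4ccc(OCc5ccccc5)c(OCc5ccccc5)c4)[C@@H]3O)c2O[C@@H]1c1cc(OCc5ccccc5)c(OCc5ccccc5)c(OCc5ccccc5)c1)c1cc(OCc5ccccc5)c(OCc5ccccc5)c(OCc5ccccc5)c1 | intermediate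
13 | 4-bromo-1,2-bis(benzyloxy)benzene | Brc1ccc(OCc2ccccc2)c(OCc2ccccc2)c1 | starting material
14 | 3,3-diethoxyprop-1-yne | C#CC(OCC)OCC | starting material
15 | 1,2-bis(benzyloxy)-4-(3,3-diethoxyprop-1-yn-1-yl)benzene | CCOC(OCC)C#Cc1ccc(OCc2ccccc2)c(OCc2ccccc2)c1 | intermediate
16 | (Z)-1,2-bis(benzyloxy)-4-(3,3-diethoxyprop-1-en-1-yl)benzene | CCOC(OCC)/C=C\c1ccc(OCc2ccccc2)c(OCc2ccccc2)c1 | intermediate
17 | (2S,3S)-2-[3,4-bis(benzyloxy)phenyl]-3-(diethoxymethyl)oxirane (cis) | CCOC(OCC)[C@H]1O[C@H]1c1ccc(OCc2ccccc2)c(OCc2ccccc2)c1 | intermediate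
18 | aryl ether acetal, 12 O-alkylated with a (1R,2S)-1-[3,4-bis(benzyloxy)phenyl]-3,3-diethoxy-2-hydroxypropyl group | O=C(O[C@@H]1[C@@H](c2c(OCc5ccccc5)cc(OCc5ccccc5)cc2O[C@H](c2ccc(OCc5ccccc5)c(OCc5ccccc5)c2)[C@H](O)C(OCC)OCC)c2c(OCc5ccccc5)cc(OCc5ccccc5)c([C@H]3c4c(OCc5ccccc5)cc(OCc5ccccc5)cc4O[C@H](c4ccc(OCc5ccccc5)c(OCc5ccccc5)c4)[C@@H]3O)c2O[C@@H]1c1cc(OCc5ccccc5)c(OCc5ccccc5)c(OCc5ccccc5)c1)c1cc(OCc5ccccc5)c(OCc5ccccc5)c(OCc5ccccc5)c1 | intermediate
19 | (+)-catechin, (2R,3S) | O[C@H]1Cc2c(O)cc(O)cc2O[C@@H]1c1ccc(O)c(O)c1 | starting material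
20 | 5,7,3',4'-tetra-O-benzyl-(+)-catechin | O[C@H]1Cc2c(OCc5ccccc5)cc(OCc5ccccc5)cc2O[C@@H]1c1ccc(OCc5ccccc5)c(OCc5ccccc5)c1 | intermediate
21 | 4-ethoxyflavan, 18 ring-closed at C4–C4a of unit 3 (2,3-cis, both C4 epimers, 4-OEt) | O=C(O[C@@H]1[C@@H](c2c(OCc5ccccc5)cc(OCc5ccccc5)c3c2O[C@H](c2ccc(OCc5ccccc5)c(OCc5ccccc5)c2)[C@H](O)C3OCC)c2c(OCc5ccccc5)cc(OCc5ccccc5)c([C@H]3c4c(OCc5ccccc5)cc(OCc5ccccc5)cc4O[C@H](c4ccc(OCc5ccccc5)c(OCc5ccccc5)c4)[C@@H]3O)c2O[C@@H]1c1cc(OCc5ccccc5)c(OCc5ccccc5)c(OCc5ccccc5)c1)c1cc(OCc5ccccc5)c(OCc5ccccc5)c(OCc5ccccc5)c1 | intermediate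
22 | icosa-O-benzyl ether of the target tetramer (all twenty phenols benzylated, three C3 hydroxyls free) | O=C(O[C@@H]1[C@@H](c2c(OCc5ccccc5)cc(OCc5ccccc5)c3c2O[C@H](c2ccc(OCc5ccccc5)c(OCc5ccccc5)c2)[C@H](O)[C@H]3c2c(OCc5ccccc5)cc(OCc5ccccc5)c3c2O[C@H](c2ccc(OCc5ccccc5)c(OCc5ccccc5)c2)[C@@H](O)C3)c2c(OCc5ccccc5)cc(OCc5ccccc5)c([C@H]3c4c(OCc5ccccc5)cc(OCc5ccccc5)cc4O[C@H](c4ccc(OCc5ccccc5)c(OCc5ccccc5)c4)[C@@H]3O)c2O[C@@H]1c1cc(OCc5ccccc5)c(OCc5ccccc5)c(OCc5ccccc5)c1)c1cc(OCc5ccccc5)c(OCc5ccccc5)c(OCc5ccccc5)c1 | intermediate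
23 | epicatechin-(4β→8)-epigallocatechin 3-O-gallate-(4β→8)-epicatechin-(4β→8)-catechin | O=C(O[C@@H]1[C@@H](c2c(O)cc(O)c3c2O[C@H](c2ccc(O)c(O)c2)[C@H](O)[C@H]3c2c(O)cc(O)c3c2O[C@H](c2ccc(O)c(O)c2)[C@@H](O)C3)c2c(O)cc(O)c([C@H]3c4c(O)cc(O)cc4O[C@H](c4ccc(O)c(O)c4)[C@@H]3O)c2O[C@@H]1c1cc(O)c(O)c(O)c1)c1cc(O)c(O)c(O)c1 | target

**Totals and risks**

Total step count: 15. Longest linear sequence: 9 steps (steps 3, 4, 5, 6, 7, 8, 12, 14 and 15, from (−)-epigallocatechin).

Steps most likely to fail:

1. Step 14 (proposed new method). What may go wrong: 20 may capture the open-chain oxocarbenium ion twice before the ring closes; the benzylic aryl ether at C2 may ionise, losing configuration or the side chain; the free C8 of unit 1 may cause oligomerisation; facial selectivity at C4 may be poor. The fallback uses known chemistry only and gives up the de novo closure of ring C of unit 3. It sets out from 10, with 3 and 20 as partners. TMSOTf-catalysed Friedel–Crafts coupling of 3 with excess 20 (CH2Cl2, −78 °C) gives octa-O-benzylprocyanidin B1 F1, the benzylated epicatechin-(4β→8)-catechin dimer. AgOTf activation of thioether 10 in the presence of F1 (CH2Cl2, −30 to 0 °C) then joins C4 of unit 2 to C8 of the upper unit of F1, the most nucleophilic carbon of a dimeric flavan nucleophile. This comes back to the route at 22, leaving only step 15.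

2. Step 12. What may go wrong: the hindered phenoxide may open the epoxide too slowly; partial SN1 character at the electron-rich benzylic carbon may erode configuration; attack may occur at the other epoxide carbon; the epoxide may rearrange to a carbonyl compound under heating. The fallback forms the ether bond before the phenol becomes hindered. It sets out from 11 and 17: Cs2CO3-mediated opening of 17 by the unhindered phenol 11 (DMF, 60 °C) gives aryl ether acetal F2. AgOTf-mediated coupling of thioether 10 with F2, buffered with 2,6-di-tert-butyl-4-methylpyridine to protect the acetal, alkylates a ring carbon ortho to the ether oxygen (two of the three open carbons). This comes back to the route at 18, after separation from any isomer formed at the carbon between the two benzyloxy groups.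

3. Step 11. What may go wrong: leakage to the trans-epoxide through the stepwise radical pathway of the manganese oxo species; moderate enantioselectivity with the bulky acetal substituent; acid-promoted rearrangement of the electron-rich epoxide during isolation. The fallback replaces metal-oxo transfer by a hydroxyl-directed, stereospecific epoxidation and sets out from 13. Sonogashira coupling of 13 with prop-2-yn-1-ol gives propargylic alcohol F3, and Lindlar semihydrogenation gives Z-allylic alcohol F4. Sharpless asymmetric epoxidation (Ti(OiPr)4, D-(−)-diethyl tartrate, tert-butyl hydroperoxide, 4 Å MS, CH2Cl2, −20 °C) gives cis-epoxy alcohol F5, and Parikh–Doering oxidation (SO3·pyridine, DMSO, Et3N) gives cis-epoxy aldehyde F6. Acetalisation with triethyl orthoformate and catalytic pyridinium p-toluenesulfonate in ethanol comes back to the route at 17.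

Further compounds

F1 | step 14 | octa-O-benzylprocyanidin B1, 5,7,3',4'-tetra-O-benzylepicatechin-(4β→8)-5,7,3',4'-tetra-O-benzylcatechin | c1c(OCc5ccccc5)cc(OCc5ccccc5)c2c1O[C@H](c1ccc(OCc5ccccc5)c(OCc5ccccc5)c1)[C@H](O)[C@H]2c1c(OCc5ccccc5)cc(OCc5ccccc5)c2c1O[C@H](c1ccc(OCc5ccccc5)c(OCc5ccccc5)c1)[C@@H](O)C2
F2 | step 12 | (2S,3R)-3-[3,4-bis(benzyloxy)phenyl]-3-[3,5-bis(benzyloxy)phenoxy]-1,1-diethoxypropan-2-ol | c1c(OCc2ccccc2)cc(OCc2ccccc2)cc1O[C@H](c1ccc(OCc2ccccc2)c(OCc2ccccc2)c1)[C@H](O)C(OCC)OCC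
F3 | step 11 | 3-[3,4-bis(benzyloxy)phenyl]prop-2-yn-1-ol | OCC#Cc1ccc(OCc2ccccc2)c(OCc2ccccc2)c1
F4 | step 11 | (Z)-3-[3,4-bis(benzyloxy)phenyl]prop-2-en-1-ol | OC/C=C\c1ccc(OCc2ccccc2)c(OCc2ccccc2)c1
F5 | step 11 | [(2R,3S)-3-[3,4-bis(benzyloxy)phenyl]oxiran-2-yl]methanol (cis) | OC[C@H]1O[C@H]1c1ccc(OCc2ccccc2)c(OCc2ccccc2)c1
F6 | step 11 | (2S,3S)-3-[3,4-bis(benzyloxy)phenyl]oxirane-2-carbaldehyde (cis) | O=C[C@H]1O[C@H]1c1ccc(OCc2ccccc2)c(OCc2ccccc2)c1
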